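Each closed, stirred flask holds a charge of starting material under gas held at 0.57 mM, and I take starting material as the limiting reagent. My ledger therefore has two columns: target made and starting material left.

common to all: gas 0.57 mM (held)
- south-west: starting material 8.5 mM; free enzyme 1.7 µM; temperature −30 °C; run made earlier
- north: starting material 13 mM; free enzyme 1.7 µM; temperature 5 °C; run made earlier
- south: starting material 17 mM; free enzyme 0.85 µM; temperature −30 °C; run made earlier
- elm: starting material 17 mM; free enzyme 1.7 µM; temperature 35 °C; time 50 h
- ash: starting material 17 mM; free enzyme 1.7 µM; temperature −25 °C; time 50 h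
- oak: starting material 17 mM; free enzyme 1.7 µM; temperature 5 °C; time 50 h

- south-west (time / h: target / %, starting material / %): 96.0: 3.6, 96.9; 240: 8.5, 91.5; 480: 17.4, 82.6; 720: 25.8, 74.6; 960: 34.0, 66.1
- north (time / h: target / %, starting material / %): 20.0: 22.2, 77.7; 40.0: 44.1, 54.9; 96.0: 98.7, 1.3; 144: 99.8, 0; 192: 100.2, 0.1
- south (time / h: target / %, starting material / %): 72.0: 0.8, 99.7; 144: 1.5, 98.7; 288: 2.5, 97.6; 480: 4.3, 95.3; 960: 8.2, 90.5

(each reading ± 0.3 percentage points)

- what was read earlier has a scatter of 0.3 percentage points, one standard deviation
- at the start none of the gas is in solution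

1. which flask leads in amount of target, in percent of the starting material charged ("all alike" within 1.5 percentage points) (elm / ash / oak / all alike)
2. how much target is there at the end, in percent of the starting material charged: elm
3. how much target is there at the end, in percent of the starting material charged: ash
4. how much target is there at the end, in percent of the starting material charged: oak

The books balance in the south-west run, which closes at 34.0% target and 66.1% starting material after 960 h. I call N the turnover frequency: moles of target per hour per mole of enzyme charged. The south-west run reads N = 1.77 h⁻¹. The south run, at the same temperature with twice the starting material and half the enzyme, reads 1.71 h⁻¹. The two readings lie close together with both charges changed, so I write the ledger entry as N times enzyme charged times time, with no term for starting material. The north run reads 84.3 h⁻¹ at 5 °C, and an Arrhenius line through these readings has an activation energy of 62.1 kJ mol⁻¹.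

On that line ash has N = 3.29 h⁻¹, the turnover frequency at its temperature, so I book 1.64% for ash. Oak, at the north temperature, gets 42.2%. For elm the line gives 1150 h⁻¹, and the 10000 turnovers its charge needs would take 8.70 h, less than the 50 h allowed. I book full conversion, provided the enzyme lasts, which no reading at 35 °C shows.

The forecast names elm as leader, with 100%, 1.6% and 42% for elm, ash and oak, and calls the elm figure “a long extrapolation”.

The flasks give 1.04% in elm, 1.72% in ash and 42.8% in oak, so oak leads.

    gas ⇌ second substrate, rate k1*(csat - [second substrate]) (kL = 2.98 h⁻¹)
    second substrate + loaded enzyme ⇌ second complex (K = 3300 M⁻¹, k = 28300 M⁻¹ s⁻¹, Ea = 10.0 kJ mol⁻¹, ΔH = −29.0 kJ mol⁻¹)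
    starting material + free enzyme ⇌ first complex (K = 90.5 M⁻¹, k = 1.75 × 10⁶ M⁻¹ h⁻¹, Ea = 43.0 kJ mol⁻¹, ΔH = −35.0 kJ mol⁻¹)
    free enzyme → unfolded enzyme (k = 0.00281 h⁻¹, Ea = 269 kJ mol⁻¹)
    second complex → free enzyme + target (k = 144 h⁻¹, Ea = 68.0 kJ mol⁻¹)
    first complex → loaded enzyme + first product (k = 3260 h⁻¹, Ea = 76.0 kJ mol⁻¹)
    (constants at 5 °C)

In elm, target stands at 1.04% after 25.0 h and at 1.04% after 50.0 h, with unfolded enzyme at 100% of the catalyst by the first of these times; the target found comes to 104 turnovers on average per enzyme charged, fewer than the 10000 its charge needs. In ash, unfolded enzyme stands at 0% and second complex holds 83.8% of the catalyst after 50.0 h, and N = 3.29 h⁻¹ books 0.279 mM against 0.293 mM of target found.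

A neighbour like ash, but with 4.2 mM of starting material, gets the same 0.279 mM from N, which is 6.65% of its charge. The computed flask gives 6.82%.

(Readings and results stem from a simulated flask for substances that don't exist, and the scatter is random.)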